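## The problem

The target **19** is a diaryl ether with no stereocentres. Ring A is a methyl benzoate whose ester carbon C1 lies between a prenyl ether (C2) and the bridging oxygen (C6), with a methyl group at C4. Ring B carries the bridging oxygen at C1', a hydroxymethyl group at C2' and methoxy groups at C4' and C6'. The bridging oxygen has three ortho neighbours, two of them on the electron-rich ring B, so joining two finished arenes by metal-mediated coupling or by addition–elimination on ring A would be hindered and electronically mismatched. Stereocentres that appear on the way control nothing and only have to be erasable. The fragile groups are the prenyl aryl ether (acid, halogens, quinone oxidants, hydrogenation, Claisen rearrangement on strong heating), the primary benzylic alcohol, and the ring A ester. That ester is shielded from outside attack but lies within five-membered reach of any carbanion on the atom bound to the bridging oxygen. The enabling feature is the 1,3-placement of the oxygens at C4' and C6' with C5' between them: ring B is a masked cyclohexane-1,3-dione in which C1' is alpha to the C6' carbonyl and C2' is beta to the C4' carbonyl through C3'. A malonate carbon that already bears the ring A oxygen can therefore become C1' (one ester carbon becoming C6'), and a methyl enone can supply C2'–C5', so the hindered ether bond is made by a plain SN2 reaction before ring B exists.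

## Retrosynthesis

**19 from 18.** The O–H bond of the C2' hydroxymethyl group is replaced by O–Si, giving the tert-butyldimethylsilyl ether **18**. A free benzylic alcohol would interfere with enolate, selenium and alkylation chemistry, and the silyl group comes in with the enone building block at no cost in steps. The forward step is a fluoride cleavage, buffered so that the freed alkoxide does not reach the ring A ester.

**18 back to 12.** The two O–CH3 bonds on ring B are cut one at a time and two hydrogens are returned to C1' and C2'. Ether **18** comes from phenol **17** (O–CH3 at C6'). Phenol **17** is the enol form of dienone **16**, which arises from the vinylogous ester **13** by dehydrogenation across C1'–C2' through selenide **14** and selenoxide **15**. Enol ether **13** comes from dione **12** by O-methylation at C4'. A one-step oxidative aromatisation of the dione (halogen, quinone or metal-catalysed dehydrogenation) is the obvious neighbour, but each such reagent also attacks or cleaves the prenyl ether. Fixing one oxygen as its methyl ether first leaves a ketone with a single alpha' position, and cold enolate selenenylation with selenoxide elimination is the mildest dehydrogenation available. The precursor **12** has no aromatic ring B and only two stereocentres of no consequence. The forward steps need O-methylation at the less hindered oxygen, enolisation at C1' and a syn hydrogen at C2'.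

**12 from 10.** The C1'–H bond is replaced by C1'–CO2CH3, giving keto ester **10**. The extra ester makes C1' a malonate carbon, the most acidic and most reliable donor position in the molecule. The price is one step: the forward reaction must hydrolyse this ester beside the more shielded ring A ester and lose carbon dioxide through keto acid **11**.

**10 from 5 and 8 (key disconnection).** The bonds C1'–C2' and C5'–C6' are cut, opening ring B to the aryloxymalonate **5** and the silyloxy enone **8**; the open-chain Michael adduct **9** lies between them. Other cuts of the dione ring would make the aryloxy-bearing carbon an electrophile or would need a preformed 1,3-diketone donor. This cut uses the malonate carbon as the only possible nucleophile and leaves the aryl–oxygen bond to earlier, simpler chemistry. Both precursors are acyclic apart from ring A and are each one or two steps from catalog compounds. The forward reaction must let the malonate anion add to the enone faster than it acylates on the ring A ester.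

**5 from 3 and 4, and 3 from 1 and 2.** The O–C1' bond is cut to give phenol **3** and dimethyl bromomalonate **4**. The O–prenyl bond is cut to give the symmetrical methyl 2,6-dihydroxy-4-methylbenzoate **1** and prenyl bromide **2**. The prenyl group goes on first: the first alkylation of a symmetrical diol needs no regiocontrol, and a malonate C–H already in place would itself be prenylated under base. Both forward reactions are Williamson alkylations of a hydrogen-bonded phenol.

**8 from 6 and 7.** The C2'=C3' double bond of the enone is cut to (tert-butyldimethylsilyloxy)acetaldehyde **6** and the acetonyl ylide **7**. A stabilised ylide gives the E enone directly; the geometry is in any case lost in the Michael step.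

## Roads not taken

Alternative 1: Ring A would be cut at C1–C2 and C3–C4 and built by an inverse-electron-demand [4+2] cycloaddition. The partners are the pyrone ester A2, methyl 4-(2-formyl-4,6-dimethoxyphenoxy)-6-methyl-2-oxo-2H-pyran-3-carboxylate, and the ketene acetal A3, 1,1-dimethoxyethene. The bicyclic lactone loses carbon dioxide and then methanol to give the benzoate A1, methyl 2-(2-formyl-4,6-dimethoxyphenoxy)-6-methoxy-4-methylbenzoate.
- Merits: the diaryl ether again comes from an addition–elimination (the phenoxide of aldehyde A4, 2-hydroxy-3,5-dimethoxybenzaldehyde, on an activated 4-position of the pyrone), not from an aryl coupling. The pyrone-to-salicylate conversion is an established reaction type with fixed regiochemistry. Ring A arrives aromatic in one step.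
- Weak points: in A2 the 4-aryloxy donor and the 6-methyl group both lower the reactivity of the diene at the carbon the acetal must attack. The ring B aldehyde is exposed to a strongly nucleophilic ketene acetal at the temperature needed. A1 has a methyl ether where the target has the prenyl ether, so a chelation-controlled demethylation beside two other aryl methyl ethers, a prenylation and an aldehyde reduction must follow. A4 itself must be prepared.
- Comparison: in precedent for its key step and in avoiding a late aromatisation, this road is better than the chosen plan. The chosen plan sets against it that the prenyl ether and the ring B oxygen pattern are final from the start, with no selective ether cleavage, and that all its building blocks are catalog compounds.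

Alternative 2: Ring A would be cut at C4–C5 and C1–C2. The lithium dienolate of the butenoate A6, methyl (E)-3-{2-[(tert-butyldimethylsilyloxy)methyl]-4,6-dimethoxyphenoxy}but-2-enoate (generated with LiN(iPr)2), adds through its gamma carbon to methyl crotonate A7 and closes by Claisen condensation. The product is the cyclohexenone A5, racemic methyl 2-{2-[(tert-butyldimethylsilyloxy)methyl]-4,6-dimethoxyphenoxy}-4-methyl-6-oxocyclohex-1-ene-1-carboxylate. Dehydrogenation to the salicylate, prenylation and desilylation would follow.
- Merits: ring B enters complete and aromatic from phenol A8, 2-[(tert-butyldimethylsilyloxy)methyl]-4,6-dimethoxyphenol. The only oxidation is done before the prenyl group is present, so robust oxidants are allowed. The endgame is three steps against five. In these respects it is better than the chosen plan.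
- Weak points: the dienolate is ambident and must react at the gamma and not the alpha carbon. A7 is a sluggish acceptor and is itself deprotonated by amide bases. The aryl vinyl ether bond of A6 can be cleaved by addition–elimination with the amide base or with the methoxide released in the ring closure. A8 is a tetrasubstituted arene that needs its own multistep, regiodefined synthesis.
- Comparison: the chosen plan sets against the shorter endgame a donor that is a single, non-ambident stabilised carbanion under equilibrating conditions, and the fact that no aromatic building block beyond a commercial benzoate is needed.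

Alternative 3: The bonds O–C6 and C1–carboxyl would be cut across an aryne. CsF would free the benzyne A11, 3-(methoxymethoxy)-5-methylbenzyne, from the silyl triflate A10, 3-(methoxymethoxy)-5-methyl-2-(trimethylsilyl)phenyl trifluoromethanesulfonate. The cesium salt of phenol A8 adds at C6, the position remote from the alkoxy group, and the aryl anion at C1 is trapped by carbon dioxide A12. The product is the acid A9, 2-{2-[(tert-butyldimethylsilyloxy)methyl]-4,6-dimethoxyphenoxy}-6-(methoxymethoxy)-4-methylbenzoic acid.
- Merits: this is the most convergent road. Both rings are aromatic throughout, no oxidation level is adjusted, and the regiochemistry of aryne capture is predictable.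
- Weak points: the step is a three-component competition in which protonation of the aryl anion, or reversible carboxylation of the phenoxide itself, can win. A doubly ortho-substituted phenoxide is a poor aryne trap. The fluoride that generates A11 also attacks the primary silyl ether of A8. A10 and A8 each need several steps. Esterification, removal of the methoxymethyl group, prenylation and desilylation remain.
- Comparison: if the coupling performed, this would be the shortest road in longest linear sequence and the best in convergence. The chosen plan sets against it that none of its steps is a three-way competition, that its starting materials need no preparation, and that the acid-sensitive prenyl ether is never exposed to an acidic deprotection.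

Key step: step 4

Remark: compounds 1, 2, 4, 6 and 7 are taken to be catalog compounds.

Remark: O-methylation of dione 12 is assumed to fall on the less hindered oxygen at C4'. Methylation at the other oxygen would not break the route, because dehydrogenation from the C3' side and the final methylation lead to the same dimethyl ether 18.

## Route

Step 1
Reactants: 1 methyl 2,6-dihydroxy-4-methylbenzoate; 2 prenyl bromide (1-bromo-3-methylbut-2-ene)
Product: 3 methyl 2-hydroxy-4-methyl-6-(3-methylbut-2-enyloxy)benzoate
Conditions: K2CO3 (1.1 equiv), 2 (1.0 equiv), acetone, rt → 40 °C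
Reagents that add atoms: none
Why: Williamson etherification of a symmetrical diol, so no regiochemical question arises. After the first alkylation the remaining hydroxyl is held by a strong hydrogen bond to the ester carbonyl and is much less nucleophilic, which with one equivalent of halide should stop the reaction at the monoether.

Step 2
Reactants: 3 methyl 2-hydroxy-4-methyl-6-(3-methylbut-2-enyloxy)benzoate; 4 dimethyl bromomalonate
Product: 5 dimethyl 2-[2-(methoxycarbonyl)-5-methyl-3-(3-methylbut-2-enyloxy)phenoxy]malonate
Conditions: K2CO3 (2 equiv), 4 (1.3 equiv), acetone, reflux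
Reagents that add atoms: none
Why: SN2 displacement of bromide from a doubly activated carbon by the phenoxide (Williamson-type O-alkylation), as in the preparation of aryloxymalonates from ortho-carbonyl phenols. A carbonate base in an aprotic solvent without added alkoxide should leave the product at the malonate stage and not drive it on to acylation of the ortho ester.

Step 3
Reactants: 6 (tert-butyldimethylsilyloxy)acetaldehyde; 7 1-(triphenylphosphoranylidene)propan-2-one
Product: 8 (E)-5-(tert-butyldimethylsilyloxy)pent-3-en-2-one
Conditions: CH2Cl2, rt
Reagents that add atoms: none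
Why: Wittig olefination with a stabilised acyl ylide, which gives the E enone.

Step 4
Reactants: 5 dimethyl 2-[2-(methoxycarbonyl)-5-methyl-3-(3-methylbut-2-enyloxy)phenoxy]malonate; 8 (E)-5-(tert-butyldimethylsilyloxy)pent-3-en-2-one
Product: 10 methyl 6-[(tert-butyldimethylsilyloxy)methyl]-1-[2-(methoxycarbonyl)-5-methyl-3-(3-methylbut-2-enyloxy)phenoxy]-2,4-dioxocyclohexane-1-carboxylate (racemic diastereomer mixture), via Michael adduct 9 (not isolated)
Conditions: NaOMe (0.2 equiv), 8 (1.3 equiv), MeOH, 0 °C → rt; then NaOMe (1.5 equiv), 50 °C; 1 M HCl to pH 3, 0 °C
Reagents that add atoms: none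
Why: Proposed new method: methoxide removes the only C–H of aryloxymalonate 5, and the stabilised tertiary carbanion adds in a Michael reaction to the beta carbon of enone 8 (bond C1'–C2') to give adduct 9; with a full equivalent of base the methyl ketone is enolised on its methyl side (C5') and attacks one of the two equivalent malonate ester carbons (C6') in a 6-exo-trig Claisen closure that expels methoxide. The closest known reaction type is the dimedone-type Michael–Claisen annulation of malonates and 2-alkylmalonates with enones; a 2-aryloxymalonate has not served as the donor, and the reasoning is that the oxygen substituent keeps the carbanion soft and stabilised while adding only moderate bulk. The closure should be irreversible in practice because the product is held as the delocalised enolate of the cyclohexane-1,3-dione. C2' is set in the Michael step and C1' becomes stereogenic only when one of its two ester groups is consumed in the closure; nothing controls either centre and nothing needs to, since both carbons become sp2 on aromatisation. The selectivity that matters is that of the carbanion for the enone over the ortho ester of ring A (a five-membered Dieckmann closure): that ester is shielded by two ortho oxygens, the Michael stage is run cold with substoichiometric base so that the malonate C–H is used up before forcing conditions are applied, and an acyl adduct on ring A has no acidic hydrogen and can revert. Regiochemistry is fixed because only the malonate carbon is nucleophilic and only the methyl side of the ketone reaches an ester through a six-membered transition state.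

Step 5
Reactants: 10 methyl 6-[(tert-butyldimethylsilyloxy)methyl]-1-[2-(methoxycarbonyl)-5-methyl-3-(3-methylbut-2-enyloxy)phenoxy]-2,4-dioxocyclohexane-1-carboxylate
Product: 12 methyl 2-({6-[(tert-butyldimethylsilyloxy)methyl]-2,4-dioxocyclohexyl}oxy)-4-methyl-6-(3-methylbut-2-enyloxy)benzoate (racemic diastereomer mixture), via keto acid 11 (not isolated)
Conditions: LiOH·H2O (4 equiv), THF/MeOH/H2O, 40 °C; 1 M HCl to pH 3, 0 °C; PhMe, 60 °C
Reagents that add atoms: none
Why: Ester hydrolysis followed by decarboxylation of the beta-keto acid, the classical end of a dimedone-type synthesis; the dione is protected as its enolate against retro-Claisen opening. The benzoate of ring A, flanked by two ortho oxygens, is the more shielded ester and should hydrolyse more slowly than the alpha-aryloxy ester at C1'.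

Step 6
Reactants: 12 methyl 2-({6-[(tert-butyldimethylsilyloxy)methyl]-2,4-dioxocyclohexyl}oxy)-4-methyl-6-(3-methylbut-2-enyloxy)benzoate
Product: 13 methyl 2-({6-[(tert-butyldimethylsilyloxy)methyl]-4-methoxy-2-oxocyclohex-3-en-1-yl}oxy)-4-methyl-6-(3-methylbut-2-enyloxy)benzoate (racemic diastereomer mixture)
Conditions: Me2SO4 (1.2 equiv), K2CO3, acetone, 50 °C
Reagents that add atoms: dimethyl sulfate, COS(=O)(=O)OC
Why: O-alkylation of the vinylogous acid anion with a hard methylating agent. The oxygen at C4' is remote from the aryloxy-bearing C1' and should react preferentially, and the resulting enone avoids allylic strain between the methoxy group and the C1' substituent.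

Step 7
Reactants: 13 methyl 2-({6-[(tert-butyldimethylsilyloxy)methyl]-4-methoxy-2-oxocyclohex-3-en-1-yl}oxy)-4-methyl-6-(3-methylbut-2-enyloxy)benzoate
Product: 17 methyl 2-{2-[(tert-butyldimethylsilyloxy)methyl]-6-hydroxy-4-methoxyphenoxy}-4-methyl-6-(3-methylbut-2-enyloxy)benzoate, via selenide 14 (not isolated), via selenoxide 15 (not isolated), via dienone 16 (not isolated)
Conditions: LiN(iPr)2 (1.1 equiv), THF, −78 °C; PhSeBr (1.05 equiv), −78 °C; aqueous NH4Cl; crude 14: mCPBA (1.0 equiv), CH2Cl2, −78 °C; iPr2NH, −78 °C → rt
Reagents that add atoms: none
Why: Kinetic alpha'-deprotonation of the vinylogous ester at C1' and selenenylation give 14; oxidation to 15 and selenoxide syn elimination through the only beta hydrogen (C2'–H) give dienone 16, the keto tautomer of a phenol, which enolises to 17. Selenium should enter anti to the silyloxymethyl group, which places it syn to C2'–H as the elimination requires. The enolate is trapped cold before it can acylate on the ring A ester, and one equivalent of peracid at −78 °C with an amine buffer should spare the prenyl double bond.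

Step 8
Reactants: 17 methyl 2-{2-[(tert-butyldimethylsilyloxy)methyl]-6-hydroxy-4-methoxyphenoxy}-4-methyl-6-(3-methylbut-2-enyloxy)benzoate
Product: 18 methyl 2-{2-[(tert-butyldimethylsilyloxy)methyl]-4,6-dimethoxyphenoxy}-4-methyl-6-(3-methylbut-2-enyloxy)benzoate
Conditions: MeI (3 equiv), K2CO3, acetone, 50 °C
Reagents that add atoms: iodomethane, CI
Why: Williamson methylation of the only free phenol; no other acidic O–H or C–H is present.

Step 9
Reactants: 18 methyl 2-{2-[(tert-butyldimethylsilyloxy)methyl]-4,6-dimethoxyphenoxy}-4-methyl-6-(3-methylbut-2-enyloxy)benzoate
Product: 19 methyl 2-[2-(hydroxymethyl)-4,6-dimethoxyphenoxy]-4-methyl-6-(3-methylbut-2-enyloxy)benzoate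
Conditions: Bu4NF (1.5 equiv), AcOH (1.5 equiv), THF, 0 °C → rt
Reagents that add atoms: none
Why: Fluoride-induced cleavage of a primary silyl ether. Acetic acid buffers the liberated alkoxide so that it does not attack the ring A ester, and neither the prenyl ether nor the methyl ethers are touched.

## Compound list

1 | methyl 2,6-dihydroxy-4-methylbenzoate | COC(=O)c1c(O)cc(C)cc1O | starting material
2 | prenyl bromide (1-bromo-3-methylbut-2-ene) | CC(C)=CCBr | starting material
3 | methyl 2-hydroxy-4-methyl-6-(3-methylbut-2-enyloxy)benzoate | COC(=O)c1c(O)cc(C)cc1OCC=C(C)C | intermediate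
4 | dimethyl bromomalonate | COC(=O)C(Br)C(=O)OC | starting material
5 | dimethyl 2-[2-(methoxycarbonyl)-5-methyl-3-(3-methylbut-2-enyloxy)phenoxy]malonate | COC(=O)C(Oc1cc(C)cc(OCC=C(C)C)c1C(=O)OC)C(=O)OC | intermediate
6 | (tert-butyldimethylsilyloxy)acetaldehyde | CC(C)(C)[Si](C)(C)OCC=O | starting material
7 | 1-(triphenylphosphoranylidene)propan-2-one | CC(=O)C=P(c1ccccc1)(c1ccccc1)c1ccccc1 | starting material
8 | (E)-5-(tert-butyldimethylsilyloxy)pent-3-en-2-one | CC(=O)/C=C/CO[Si](C)(C)C(C)(C)C | intermediate
9 | Michael adduct (not isolated): dimethyl 2-[1-(tert-butyldimethylsilyloxy)-4-oxopentan-2-yl]-2-[2-(methoxycarbonyl)-5-methyl-3-(3-methylbut-2-enyloxy)phenoxy]malonate, racemic | COC(=O)C(Oc1cc(C)cc(OCC=C(C)C)c1C(=O)OC)(C(=O)OC)C(CO[Si](C)(C)C(C)(C)C)CC(C)=O | intermediate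
10 | methyl 6-[(tert-butyldimethylsilyloxy)methyl]-1-[2-(methoxycarbonyl)-5-methyl-3-(3-methylbut-2-enyloxy)phenoxy]-2,4-dioxocyclohexane-1-carboxylate, racemic mixture of diastereomers, handled as its enol | COC(=O)C1(Oc2cc(C)cc(OCC=C(C)C)c2C(=O)OC)C(=O)CC(=O)CC1CO[Si](C)(C)C(C)(C)C | intermediate
11 | keto acid (not isolated): 6-[(tert-butyldimethylsilyloxy)methyl]-1-[2-(methoxycarbonyl)-5-methyl-3-(3-methylbut-2-enyloxy)phenoxy]-2,4-dioxocyclohexane-1-carboxylic acid, racemic mixture of diastereomers | OC(=O)C1(Oc2cc(C)cc(OCC=C(C)C)c2C(=O)OC)C(=O)CC(=O)CC1CO[Si](C)(C)C(C)(C)C | intermediate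
12 | methyl 2-({6-[(tert-butyldimethylsilyloxy)methyl]-2,4-dioxocyclohexyl}oxy)-4-methyl-6-(3-methylbut-2-enyloxy)benzoate, racemic mixture of diastereomers | COC(=O)c1c(OCC=C(C)C)cc(C)cc1OC1C(=O)CC(=O)CC1CO[Si](C)(C)C(C)(C)C | intermediate
13 | methyl 2-({6-[(tert-butyldimethylsilyloxy)methyl]-4-methoxy-2-oxocyclohex-3-en-1-yl}oxy)-4-methyl-6-(3-methylbut-2-enyloxy)benzoate, racemic mixture of diastereomers | COC(=O)c1c(OCC=C(C)C)cc(C)cc1OC1C(=O)C=C(OC)CC1CO[Si](C)(C)C(C)(C)C | intermediate
14 | selenide (not isolated): methyl 2-({6-[(tert-butyldimethylsilyloxy)methyl]-4-methoxy-2-oxo-1-(phenylselanyl)cyclohex-3-en-1-yl}oxy)-4-methyl-6-(3-methylbut-2-enyloxy)benzoate, racemic | COC(=O)c1c(OCC=C(C)C)cc(C)cc1OC1([Se]c2ccccc2)C(=O)C=C(OC)CC1CO[Si](C)(C)C(C)(C)C | intermediate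
15 | selenoxide (not isolated): methyl 2-({6-[(tert-butyldimethylsilyloxy)methyl]-4-methoxy-2-oxo-1-(phenylseleninyl)cyclohex-3-en-1-yl}oxy)-4-methyl-6-(3-methylbut-2-enyloxy)benzoate | COC(=O)c1c(OCC=C(C)C)cc(C)cc1OC1([Se](=O)c2ccccc2)C(=O)C=C(OC)CC1CO[Si](C)(C)C(C)(C)C | intermediate
16 | dienone (not isolated): methyl 2-({2-[(tert-butyldimethylsilyloxy)methyl]-4-methoxy-6-oxocyclohexa-1,4-dien-1-yl}oxy)-4-methyl-6-(3-methylbut-2-enyloxy)benzoate | COC(=O)c1c(OCC=C(C)C)cc(C)cc1OC1=C(CO[Si](C)(C)C(C)(C)C)CC(OC)=CC1=O | intermediate
17 | methyl 2-{2-[(tert-butyldimethylsilyloxy)methyl]-6-hydroxy-4-methoxyphenoxy}-4-methyl-6-(3-methylbut-2-enyloxy)benzoate | COC(=O)c1c(OCC=C(C)C)cc(C)cc1Oc1c(O)cc(OC)cc1CO[Si](C)(C)C(C)(C)C | intermediate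
18 | methyl 2-{2-[(tert-butyldimethylsilyloxy)methyl]-4,6-dimethoxyphenoxy}-4-methyl-6-(3-methylbut-2-enyloxy)benzoate | COC(=O)c1c(OCC=C(C)C)cc(C)cc1Oc1c(OC)cc(OC)cc1CO[Si](C)(C)C(C)(C)C | intermediate
19 | methyl 2-[2-(hydroxymethyl)-4,6-dimethoxyphenoxy]-4-methyl-6-(3-methylbut-2-enyloxy)benzoate (CNP0573678.0) | COC(=O)c1c(OCC=C(C)C)cc(C)cc1Oc1c(CO)cc(OC)cc1OC | target

## Step count and risks

Total: 9 steps. Longest linear sequence: 8 steps (steps 1, 2, 4, 5, 6, 7, 8 and 9, from compound 1); step 3 supplies the enone branch.

**Step 4 (key step, proposed new method).**
- What may go wrong: the malonate anion may be diverted into five-membered acylation of the ring A ester, made irreversible by loss of a methoxycarbonyl group to methoxide. The Michael equilibrium between a tertiary carbanion and a beta-substituted enone may also lie on the reactant side, so that base-induced isomerisation or oligomerisation of the gamma-silyloxy enone uses up the acceptor.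
- Fallback (known chemistry): set out from 3 and drop the second ester altogether.
  - Alkylation of 3 with methyl bromoacetate (K2CO3, acetone) should give methyl 2-(2-methoxy-2-oxoethoxy)-4-methyl-6-(3-methylbut-2-enyloxy)benzoate F1.
  - Deprotonation with LiN(iPr)2 in the presence of Me3SiCl (THF, −78 °C, in situ trapping, so that no free ester enolate lingers beside the ring A ester) should give the silyl ketene acetal methyl 2-{[2-methoxy-2-(trimethylsilyloxy)ethenyl]oxy}-4-methyl-6-(3-methylbut-2-enyloxy)benzoate F2.
  - Mukaiyama–Michael addition of F2 to enone 8 (catalytic Sc(OTf)3, CH2Cl2, −78 °C) forms the same C1'–C2' bond and gives the silyl enol ether methyl 2-({3-[(tert-butyldimethylsilyloxy)methyl]-1-methoxy-1-oxo-5-(trimethylsilyloxy)hex-4-en-2-yl}oxy)-4-methyl-6-(3-methylbut-2-enyloxy)benzoate F3.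
  - Aqueous work-up hydrolyses F3 to the keto ester methyl 2-({3-[(tert-butyldimethylsilyloxy)methyl]-1-methoxy-1,5-dioxohexan-2-yl}oxy)-4-methyl-6-(3-methylbut-2-enyloxy)benzoate F4.
  - KOtBu in THF (0 °C → rt) then closes the C5'–C6' bond by the same 6-exo Claisen condensation. The detour comes back to the route at 12 and replaces steps 4 and 5.

**Step 7.**
- What may go wrong: selenenylation at the fully substituted, aryloxy-bearing enolate carbon may be slow. The C1' lithium enolate may acylate on the ring A ester during its lifetime. Selenium may enter syn to the silyloxymethyl group, so that no syn beta hydrogen is available. Electrophilic selenium by-products may add to the prenyl alkene or to the electron-rich phenol as it forms.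
- Fallback: set out from 13. Deprotonation with LiN(iPr)2 in the presence of Me3SiCl (THF, −78 °C) should give the silyl dienol ether methyl 2-({6-[(tert-butyldimethylsilyloxy)methyl]-4-methoxy-2-(trimethylsilyloxy)cyclohexa-1,3-dien-1-yl}oxy)-4-methyl-6-(3-methylbut-2-enyloxy)benzoate F5. Saegusa–Ito oxidation with Pd(OAc)2 (1.1 equiv, MeCN, rt) follows. The palladium enolate can reach either ring face, so beta-hydride elimination does not depend on the configuration at C1'. It gives dienone 16, which enolises, and the route is rejoined at 17.

**Step 5.**
- What may go wrong: hydrolysis of a neopentyl-type ester next to an anionic enolate may be incomplete. Forcing conditions would then begin to hydrolyse the ring A ester or the silyl ether.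
- Fallback: set out from 10 and accept the loss of selectivity. KOH in aqueous MeOH at reflux should hydrolyse both esters to the diacid 6-[(tert-butyldimethylsilyloxy)methyl]-1-[2-carboxy-5-methyl-3-(3-methylbut-2-enyloxy)phenoxy]-2,4-dioxocyclohexane-1-carboxylic acid F6. Acidification to pH 3 and warming in toluene decarboxylates only the beta-keto acid position and gives 2-({6-[(tert-butyldimethylsilyloxy)methyl]-2,4-dioxocyclohexyl}oxy)-4-methyl-6-(3-methylbut-2-enyloxy)benzoic acid F7. Excess Me2SO4 with K2CO3 in acetone then methylates the carboxylate and the dione oxygen in one operation, and the route is rejoined at 13.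

**Step 2.**
- What may go wrong: alkylation of the chelated, hindered phenoxide may be sluggish. Bromine transfer from the bromomalonate to the electron-rich ring, self-condensation of the bromomalonate, or onward acylation of the ring A ester by the product anion may compete.
- Fallback: set out from 3 and form the O–C1' bond by carbenoid O–H insertion: dimethyl diazomalonate with catalytic Rh2(OAc)4 in CH2Cl2 at reflux, with no base and no halogen. This comes back to the route at 5.

## Further compounds

F1 | step 4 | methyl 2-(2-methoxy-2-oxoethoxy)-4-methyl-6-(3-methylbut-2-enyloxy)benzoate | COC(=O)COc1cc(C)cc(OCC=C(C)C)c1C(=O)OC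
F2 | step 4 | methyl 2-{[2-methoxy-2-(trimethylsilyloxy)ethenyl]oxy}-4-methyl-6-(3-methylbut-2-enyloxy)benzoate (E/Z mixture) | COC(O[Si](C)(C)C)=COc1cc(C)cc(OCC=C(C)C)c1C(=O)OC
F3 | step 4 | methyl 2-({3-[(tert-butyldimethylsilyloxy)methyl]-1-methoxy-1-oxo-5-(trimethylsilyloxy)hex-4-en-2-yl}oxy)-4-methyl-6-(3-methylbut-2-enyloxy)benzoate (racemic diastereomer mixture) | COC(=O)C(Oc1cc(C)cc(OCC=C(C)C)c1C(=O)OC)C(CO[Si](C)(C)C(C)(C)C)C=C(C)O[Si](C)(C)C
F4 | step 4 | methyl 2-({3-[(tert-butyldimethylsilyloxy)methyl]-1-methoxy-1,5-dioxohexan-2-yl}oxy)-4-methyl-6-(3-methylbut-2-enyloxy)benzoate (racemic diastereomer mixture) | COC(=O)C(Oc1cc(C)cc(OCC=C(C)C)c1C(=O)OC)C(CO[Si](C)(C)C(C)(C)C)CC(C)=O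
F5 | step 7 | methyl 2-({6-[(tert-butyldimethylsilyloxy)methyl]-4-methoxy-2-(trimethylsilyloxy)cyclohexa-1,3-dien-1-yl}oxy)-4-methyl-6-(3-methylbut-2-enyloxy)benzoate (racemic) | COC(=O)c1c(OCC=C(C)C)cc(C)cc1OC1=C(O[Si](C)(C)C)C=C(OC)CC1CO[Si](C)(C)C(C)(C)C
F6 | step 5 | 6-[(tert-butyldimethylsilyloxy)methyl]-1-[2-carboxy-5-methyl-3-(3-methylbut-2-enyloxy)phenoxy]-2,4-dioxocyclohexane-1-carboxylic acid (racemic diastereomer mixture) | OC(=O)c1c(OCC=C(C)C)cc(C)cc1OC1(C(=O)O)C(=O)CC(=O)CC1CO[Si](C)(C)C(C)(C)C
F7 | step 5 | 2-({6-[(tert-butyldimethylsilyloxy)methyl]-2,4-dioxocyclohexyl}oxy)-4-methyl-6-(3-methylbut-2-enyloxy)benzoic acid (racemic diastereomer mixture) | OC(=O)c1c(OCC=C(C)C)cc(C)cc1OC1C(=O)CC(=O)CC1CO[Si](C)(C)C(C)(C)C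
F0 | step 2 | none | none
A1 | alternative 1 | methyl 2-(2-formyl-4,6-dimethoxyphenoxy)-6-methoxy-4-methylbenzoate | COC(=O)c1c(OC)cc(C)cc1Oc1c(C=O)cc(OC)cc1OC
A2 | alternative 1 | methyl 4-(2-formyl-4,6-dimethoxyphenoxy)-6-methyl-2-oxo-2H-pyran-3-carboxylate | COC(=O)C1=C(Oc2c(C=O)cc(OC)cc2OC)C=C(C)OC1=O
A3 | alternative 1 | 1,1-dimethoxyethene | C=C(OC)OC
A4 | alternative 1 | 2-hydroxy-3,5-dimethoxybenzaldehyde | COc1cc(C=O)c(O)c(OC)c1
A5 | alternative 2 | racemic methyl 2-{2-[(tert-butyldimethylsilyloxy)methyl]-4,6-dimethoxyphenoxy}-4-methyl-6-oxocyclohex-1-ene-1-carboxylate | COC(=O)C1=C(Oc2c(CO[Si](C)(C)C(C)(C)C)cc(OC)cc2OC)CC(C)CC1=O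
A6 | alternative 2 | methyl (E)-3-{2-[(tert-butyldimethylsilyloxy)methyl]-4,6-dimethoxyphenoxy}but-2-enoate | COC(=O)/C=C(\C)Oc1c(CO[Si](C)(C)C(C)(C)C)cc(OC)cc1OC
A7 | alternative 2 | methyl (E)-but-2-enoate (methyl crotonate) | C/C=C/C(=O)OC
A8 | alternative 2 | 2-[(tert-butyldimethylsilyloxy)methyl]-4,6-dimethoxyphenol | COc1cc(CO[Si](C)(C)C(C)(C)C)c(O)c(OC)c1
A9 | alternative 3 | 2-{2-[(tert-butyldimethylsilyloxy)methyl]-4,6-dimethoxyphenoxy}-6-(methoxymethoxy)-4-methylbenzoic acid | COCOc1cc(C)cc(Oc2c(CO[Si](C)(C)C(C)(C)C)cc(OC)cc2OC)c1C(=O)O
A10 | alternative 3 | 3-(methoxymethoxy)-5-methyl-2-(trimethylsilyl)phenyl trifluoromethanesulfonate | COCOc1cc(C)cc(OS(=O)(=O)C(F)(F)F)c1[Si](C)(C)C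
A11 | alternative 3 | 3-(methoxymethoxy)-5-methylbenzyne | COCOC1=CC(C)=CC#C1
A12 | alternative 3 | carbon dioxide | O=C=O
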